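**Retrosynthetic overview**

1. Target 30 ⇐ α-methylene cis-lactone 24 by lactone opening, O-methylation, acetylation, desilylation and esterification. The 8,12-lactone is a temporary ring that locks C7/C8 and carries the methylenation.
2. 24 ⇐ dione 14 by C7 alkylation, axial reduction of C8=O with lactonisation, and Luche reduction at C3.
3. 14 ⇐ acyclic enol triflate 11 by the key step: an enantioselective Pd reductive Heck cyclisation closes ring B (C5–C10, quaternary C10), then a Dieckmann condensation closes ring A (C2–C3) in the same flask.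
4. Enabling feature: the C3(O)–C4(CH3)=C5 triad of ring A is a β-keto ester in disguise (its Z enol triflate is electrophilic at C5 and at C3); the quaternary C10–CH3 is a 1,1-disubstituted alkene whose CH2 becomes the methyl; both rings are six-membered; a temporary tert-butyl ester acidifies C2.
5. 11 ⇐ tert-butyl acetate, 3-bromo-2-(bromomethyl)prop-1-ene, methyl 4-oxobutanoate and methyl propanoate. Ring order: B, then A (one flask), then the temporary lactone.

Key step: step 8

Remark: eudesmane numbering is used in the text (decalin C1–C10, C14 on C10, C15 on C4, C11–C13 on C7); the SMILES in the compound list are authoritative.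
Assumption: methyl 4-oxobutanoate and (E)-3-methylpent-2-enoic acid are taken as purchasable; (R)-BINAP is taken as the ligand antipode that gives the 10R centre, and its antipode is used if the sense of induction is the opposite.

**Route**

Step 1
Reactants: 1 tert-butyl acetate; 2 3-bromo-2-(bromomethyl)prop-1-ene
Product: 3 tert-butyl 4-(bromomethyl)pent-4-enoate
Conditions: LDA, THF, −78 °C; then 2 (3 equiv), −78 to 0 °C
Reagents that add atoms: none
Why: Ester enolate alkylation (SN2; SN2′ gives the same product) of the symmetric bis-allylic dibromide, used in excess so that the second bromide is kept for step 2.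

Step 2
Reactants: 3 tert-butyl 4-(bromomethyl)pent-4-enoate; 4 methyl 4-oxobutanoate
Product: 5 1-tert-butyl 9-methyl 6-hydroxy-4-methylidenenonanedioate (racemic)
Conditions: Zn dust, sat. aq NH4Cl/THF, 0 °C to rt
Reagents that add atoms: none
Why: Barbier allylation; the allylzinc formed in situ adds to the aldehyde and tolerates both esters, and the racemic carbinol is oxidised in step 3.

Step 3
Reactants: 5 1-tert-butyl 9-methyl 6-hydroxy-4-methylidenenonanedioate
Product: 6 1-tert-butyl 9-methyl 4-methylidene-6-oxononanedioate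
Conditions: TPAP (cat.), NMO, 4 Å MS, CH2Cl2, rt
Reagents that add atoms: none
Why: Ley–Griffith oxidation under neutral conditions, chosen so that the β,γ-alkene should not move into conjugation.

Step 4
Reactants: 6 1-tert-butyl 9-methyl 4-methylidene-6-oxononanedioate
Product: 7 tert-butyl 5-[2-(3-methoxy-3-oxopropyl)-1,3-dioxolan-2-yl]-4-methylidenepentanoate
Conditions: (TMSOCH2)2, TMSOTf (cat.), CH2Cl2, −78 °C
Reagents that add atoms: 1,2-bis(trimethylsilyloxy)ethane C[Si](C)(C)OCCO[Si](C)(C)C
Why: Noyori ketalisation masks the C8 ketone without acid-mediated alkene migration, which makes the key-step substrate achiral and non-enolisable at C7/C9.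

Step 5
Reactants: 7 tert-butyl 5-[2-(3-methoxy-3-oxopropyl)-1,3-dioxolan-2-yl]-4-methylidenepentanoate
Product: 8 tert-butyl 5-{2-[3-(methoxy(methyl)amino)-3-oxopropyl]-1,3-dioxolan-2-yl}-4-methylidenepentanoate
Conditions: MeNHOMe·HCl, i-PrMgCl, THF, −20 °C
Reagents that add atoms: N,O-dimethylhydroxylamine hydrochloride CNOC.Cl
Why: Weinreb amide formation from the methyl ester with the magnesium amide; the hindered tert-butyl ester and the ketal should be untouched.

Step 6
Reactants: 8 Weinreb amide; 9 methyl propanoate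
Product: 10 methyl 5-{2-[5-(tert-butoxy)-2-methylidene-5-oxopentyl]-1,3-dioxolan-2-yl}-2-methyl-3-oxopentanoate
Conditions: 9 (2.2 equiv), LDA, THF, −78 °C; then 8, −78 to −30 °C
Reagents that add atoms: none
Why: Crossed Claisen condensation; the lithium enolate of methyl propanoate acylates once on the Weinreb amide (stable chelate) to give the α-methyl β-keto ester.

Step 7
Reactants: 10 α-methyl β-keto ester
Product: 11 methyl (2Z)-5-{2-[5-(tert-butoxy)-2-methylidene-5-oxopentyl]-1,3-dioxolan-2-yl}-2-methyl-3-{[(trifluoromethyl)sulfonyl]oxy}pent-2-enoate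
Conditions: NaH, Et2O, 0 °C; then Tf2O
Reagents that add atoms: trifluoromethanesulfonic anhydride O=S(=O)(OS(=O)(=O)C(F)(F)F)C(F)(F)F
Why: O-triflation of the chelated sodium enolate should give the Z enol triflate (ester and OTf cis), the geometry that later places the C3 ester next to C10.

Step 8
Reactants: 11 Z enol triflate
Product: 13 tert-butyl (4aR)-3,3-(ethylenedioxy)-4a,8-dimethyl-7-oxo-1,2,3,4,4a,5,6,7-octahydronaphthalene-6-carboxylate (C6 epimers/enol), via Heck ester 12 (not isolated)
Conditions: Pd2(dba)3 (3 mol %), (R)-BINAP (7 mol %), HCO2Na, DMF (0.01 M), 70 °C; then KOt-Bu, THF, 0 °C to rt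
Reagents that add atoms: none
Why: Proposed new method: Pd(0) inserts into the alkenyl C5–OTf bond with retention, the cationic alkenyl-Pd(BINAP) complex adds syn across the 1,1-disubstituted C10=CH2 alkene (6-exo-trig, ring B), the neopentyl Pd–CH2 cannot β-eliminate and is reduced by formate so that the CH2 becomes the angular methyl; KOt-Bu then forms the tert-butyl ester enolate, whose C2 attacks the C3 methyl ester held cis to C10 on the tetrasubstituted alkene (6-exo-trig Dieckmann condensation, ring A). The closest known reaction types are enantioselective intramolecular reductive Heck cyclisations of aryl triflates and halides onto 1,1-disubstituted alkenes, Overman-type asymmetric Heck cyclisations of alkenyl triflates, and the Dieckmann condensation; new are the alkenyl triflate in the reductive variant and the coupling of both closures in one flask. The only new stereocentre that persists, C10, is set by the chiral ligand in the insertion step on an achiral substrate; the C2 centre of the β-keto ester is enolised and is removed in step 9. The step needs insertion to outrun direct reduction of the alkenyl-Pd (sparingly soluble formate, intramolecular 6-exo closure), Z geometry so that the ester faces C10 (oxidative addition and insertion retain it, and a dienolate equilibrium would correct a leak), and enolisation at C2 only (C8 is a ketal, so no other enolisable carbonyl is present); irreversible deprotonation of the β-keto ester drives the condensation.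

Step 9
Reactants: 13 bicyclic tert-butyl β-keto ester ketal
Product: 14 (4aR)-4a,8-dimethyl-1,2,4,4a,5,6-hexahydronaphthalene-3,7-dione
Conditions: TFA/CH2Cl2/H2O, rt to 40 °C
Reagents that add atoms: water O
Why: Acidolysis of the tert-butyl ester, decarboxylation of the β-keto acid and ketal hydrolysis in one operation; the tetrasubstituted enone should be stable to acid.

Step 10
Reactants: 14 dione; 15 methyl bromoacetate
Product: 17 methyl 2-[(2R,4aR)-4a,8-dimethyl-3,7-dioxo-1,2,3,4,4a,5,6,7-octahydronaphthalen-2-yl]acetate, via enamine 16 (not isolated)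
Conditions: pyrrolidine, TsOH (cat.), PhH, reflux (Dean–Stark); then 15, MeCN, reflux; then AcOH/NaOAc/H2O, 60 °C
Reagents that add atoms: water O
Why: Stork enamine alkylation; pyrrolidine should condense with the saturated C8 ketone rather than the hindered enone, the enamine should form towards C7 away from quaternary C10, and after C-alkylation and hydrolysis C7 (α to the ketone) equilibrates to the equatorial 7R epimer.

Step 11
Reactants: 17 keto ester
Product: 19 (3aR,8aR,9aR)-5,8a-dimethyl-3,3a,4,7,8,8a,9,9a-octahydronaphtho[2,3-b]furan-2,6-dione, via hydroxy ester 18 (not isolated)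
Conditions: L-Selectride (1.05 equiv), THF, −78 °C; then 1 M HCl, rt
Reagents that add atoms: none
Why: Chemo- and stereoselective hydride reduction; the bulky borohydride should reduce the saturated ketone faster than the tetrasubstituted enone and attack from the α face (the axial C10 methyl blocks the β face), giving the axial 8β-alcohol cis to the C7 side chain, which lactonises to the temporary cis-fused lactone.

Step 12
Reactants: 19 enone lactone
Product: 20 (3aR,6S,8aR,9aR)-6-hydroxy-5,8a-dimethyl-3a,4,6,7,8,8a,9,9a-octahydronaphtho[2,3-b]furan-2(3H)-one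
Conditions: NaBH4, CeCl3·7H2O, MeOH, −20 °C
Reagents that add atoms: none
Why: Luche 1,2-reduction; hydride should add axially from the α face opposite the C10 methyl and give the equatorial 3β (3S) allylic alcohol.

Step 13
Reactants: 20 allylic alcohol
Product: 21 (3aR,6S,8aR,9aR)-6-{[tert-butyl(dimethyl)silyl]oxy}-5,8a-dimethyl-3a,4,6,7,8,8a,9,9a-octahydronaphtho[2,3-b]furan-2(3H)-one
Conditions: TBSCl, imidazole, DMF, rt
Reagents that add atoms: tert-butyldimethylsilyl chloride CC(C)(C)[Si](C)(C)Cl
Why: Silylation of the C3 alcohol so that the lactone is the only acidic site in step 14 and the two hydroxyls can be acylated differently later.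

Step 14
Reactants: 21 silyl ether lactone
Product: 22 (3aR,6S,8aR,9aR)-6-{[tert-butyl(dimethyl)silyl]oxy}-3-[(dimethylamino)methyl]-5,8a-dimethyl-3a,4,6,7,8,8a,9,9a-octahydronaphtho[2,3-b]furan-2(3H)-one (C3 epimers)
Conditions: LDA, THF, −78 °C; then CH2=NMe2+ I−, −78 °C to rt
Reagents that add atoms: N,N-dimethylmethyleneiminium iodide (Eschenmoser's salt) C=[N+](C)C.[I-]
Why: Mannich aminomethylation of the lactone enolate, the only enolisable position; the C11 configuration is irrelevant because it becomes sp2 in step 15.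

Step 15
Reactants: 22 Mannich base
Product: 24 (3aR,6S,8aR,9aR)-6-{[tert-butyl(dimethyl)silyl]oxy}-5,8a-dimethyl-3-methylidene-3a,4,6,7,8,8a,9,9a-octahydronaphtho[2,3-b]furan-2(3H)-one, via methiodide 23 (not isolated)
Conditions: MeI, MeOH, rt; then aq NaHCO3, EtOAc
Reagents that add atoms: none
Why: Quaternisation followed by E1cB (Hofmann-type) elimination of trimethylamine should give the exocyclic α-methylene lactone.

Step 16
Reactants: 24 α-methylene lactone
Product: 26 methyl 2-[(2R,3R,4aR,7S)-7-{[tert-butyl(dimethyl)silyl]oxy}-3-hydroxy-4a,8-dimethyl-1,2,3,4,4a,5,6,7-octahydronaphthalen-2-yl]prop-2-enoate, via lithium carboxylate 25 (not isolated)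
Conditions: LiOH, THF/H2O, 0 °C to rt; concentrate; MeI, DMF, 0 °C to rt
Reagents that add atoms: lithium hydroxide [Li+].[OH-]; iodomethane CI
Why: Saponification of the lactone and SN2 O-methylation of the carboxylate in one flask, so that the cis hydroxy acid is never acidified; C7 and C8 are not touched.

Step 17
Reactants: 26 hydroxy acrylate
Product: 27 methyl 2-[(2R,3R,4aR,7S)-3-acetoxy-7-{[tert-butyl(dimethyl)silyl]oxy}-4a,8-dimethyl-1,2,3,4,4a,5,6,7-octahydronaphthalen-2-yl]prop-2-enoate
Conditions: Ac2O, Et3N, DMAP, CH2Cl2, 0 °C to rt, directly on crude 26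
Reagents that add atoms: acetic anhydride CC(=O)OC(C)=O
Why: DMAP-catalysed acetylation of the axial C8 alcohol, run at once so that re-lactonisation is blocked.

Step 18
Reactants: 27 acetate silyl ether
Product: 28 methyl 2-[(2R,3R,4aR,7S)-3-acetoxy-7-hydroxy-4a,8-dimethyl-1,2,3,4,4a,5,6,7-octahydronaphthalen-2-yl]prop-2-enoate
Conditions: HF·pyridine, THF, 0 °C to rt
Reagents that add atoms: none
Why: Fluoride-mediated desilylation under weakly acidic conditions that should spare the acetate, the acrylate and the allylic C3–O bond.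

Step 19
Reactants: 28 allylic alcohol; 29 (E)-3-methylpent-2-enoic acid
Product: 30 methyl 2-[(2R,3R,4aR,7S)-3-acetoxy-4a,8-dimethyl-7-{[(2E)-3-methylpent-2-enoyl]oxy}-1,2,3,4,4a,5,6,7-octahydronaphthalen-2-yl]prop-2-enoate (target)
Conditions: 2,4,6-trichlorobenzoyl chloride, Et3N, DMAP, toluene, rt
Reagents that add atoms: none
Why: Yamaguchi esterification through the mixed anhydride acylates the C3 alcohol with retention and avoids the ketene pathway that would deconjugate or isomerise the enoate.

**Compound list**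

1 | tert-butyl acetate | CC(=O)OC(C)(C)C | starting material
2 | 3-bromo-2-(bromomethyl)prop-1-ene | C=C(CBr)CBr | starting material
3 | tert-butyl 4-(bromomethyl)pent-4-enoate | C=C(CBr)CCC(=O)OC(C)(C)C | intermediate
4 | methyl 4-oxobutanoate | COC(=O)CCC=O | starting material
5 | 1-tert-butyl 9-methyl 6-hydroxy-4-methylidenenonanedioate (racemic) | COC(=O)CCC(O)CC(=C)CCC(=O)OC(C)(C)C | intermediate
6 | 1-tert-butyl 9-methyl 4-methylidene-6-oxononanedioate | COC(=O)CCC(=O)CC(=C)CCC(=O)OC(C)(C)C | intermediate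
7 | tert-butyl 5-[2-(3-methoxy-3-oxopropyl)-1,3-dioxolan-2-yl]-4-methylidenepentanoate | COC(=O)CCC1(CC(=C)CCC(=O)OC(C)(C)C)OCCO1 | intermediate
8 | tert-butyl 5-{2-[3-(methoxy(methyl)amino)-3-oxopropyl]-1,3-dioxolan-2-yl}-4-methylidenepentanoate | CON(C)C(=O)CCC1(CC(=C)CCC(=O)OC(C)(C)C)OCCO1 | intermediate
9 | methyl propanoate | CCC(=O)OC | starting material
10 | methyl 5-{2-[5-(tert-butoxy)-2-methylidene-5-oxopentyl]-1,3-dioxolan-2-yl}-2-methyl-3-oxopentanoate | COC(=O)C(C)C(=O)CCC1(CC(=C)CCC(=O)OC(C)(C)C)OCCO1 | intermediate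
11 | methyl (2Z)-5-{2-[5-(tert-butoxy)-2-methylidene-5-oxopentyl]-1,3-dioxolan-2-yl}-2-methyl-3-{[(trifluoromethyl)sulfonyl]oxy}pent-2-enoate | COC(=O)/C(C)=C(\OS(=O)(=O)C(F)(F)F)CCC1(CC(=C)CCC(=O)OC(C)(C)C)OCCO1 | intermediate
12 | methyl (2Z)-2-[(7R)-7-[3-(tert-butoxy)-3-oxopropyl]-7-methyl-1,4-dioxaspiro[4.5]decan-8-ylidene]propanoate | COC(=O)/C(C)=C1/CCC2(OCCO2)C[C@@]1(C)CCC(=O)OC(C)(C)C | intermediate
13 | tert-butyl (4aR)-3,3-(ethylenedioxy)-4a,8-dimethyl-7-oxo-1,2,3,4,4a,5,6,7-octahydronaphthalene-6-carboxylate | CC1=C2CCC3(OCCO3)C[C@@]2(C)CC(C(=O)OC(C)(C)C)C1=O | intermediate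
14 | (4aR)-4a,8-dimethyl-1,2,4,4a,5,6-hexahydronaphthalene-3,7-dione | CC1=C2CCC(=O)C[C@@]2(C)CCC1=O | intermediate
15 | methyl bromoacetate | COC(=O)CBr | starting material
16 | (4aR)-4a,8-dimethyl-3-(pyrrolidin-1-yl)-4,4a,5,6-tetrahydronaphthalen-7(1H)-one | CC1=C2CC=C(N3CCCC3)C[C@@]2(C)CCC1=O | intermediate
17 | methyl 2-[(2R,4aR)-4a,8-dimethyl-3,7-dioxo-1,2,3,4,4a,5,6,7-octahydronaphthalen-2-yl]acetate | COC(=O)C[C@H]1CC2=C(C)C(=O)CC[C@]2(C)CC1=O | intermediate
18 | methyl 2-[(2R,3R,4aR)-3-hydroxy-4a,8-dimethyl-7-oxo-1,2,3,4,4a,5,6,7-octahydronaphthalen-2-yl]acetate | COC(=O)C[C@H]1CC2=C(C)C(=O)CC[C@]2(C)C[C@H]1O | intermediate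
19 | (3aR,8aR,9aR)-5,8a-dimethyl-3,3a,4,7,8,8a,9,9a-octahydronaphtho[2,3-b]furan-2,6-dione | O=C1C[C@H]2CC3=C(C)C(=O)CC[C@]3(C)C[C@H]2O1 | intermediate
20 | (3aR,6S,8aR,9aR)-6-hydroxy-5,8a-dimethyl-3a,4,6,7,8,8a,9,9a-octahydronaphtho[2,3-b]furan-2(3H)-one | O=C1C[C@H]2CC3=C(C)[C@@H](O)CC[C@]3(C)C[C@H]2O1 | intermediate
21 | (3aR,6S,8aR,9aR)-6-{[tert-butyl(dimethyl)silyl]oxy}-5,8a-dimethyl-3a,4,6,7,8,8a,9,9a-octahydronaphtho[2,3-b]furan-2(3H)-one | O=C1C[C@H]2CC3=C(C)[C@@H](O[Si](C)(C)C(C)(C)C)CC[C@]3(C)C[C@H]2O1 | intermediate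
22 | (3aR,6S,8aR,9aR)-6-{[tert-butyl(dimethyl)silyl]oxy}-3-[(dimethylamino)methyl]-5,8a-dimethyl-3a,4,6,7,8,8a,9,9a-octahydronaphtho[2,3-b]furan-2(3H)-one (C3 epimers) | O=C1C(CN(C)C)[C@H]2CC3=C(C)[C@@H](O[Si](C)(C)C(C)(C)C)CC[C@]3(C)C[C@H]2O1 | intermediate
23 | trimethylammoniomethyl lactone iodide (methiodide of 22) | O=C1C(C[N+](C)(C)C)[C@H]2CC3=C(C)[C@@H](O[Si](C)(C)C(C)(C)C)CC[C@]3(C)C[C@H]2O1.[I-] | intermediate
24 | (3aR,6S,8aR,9aR)-6-{[tert-butyl(dimethyl)silyl]oxy}-5,8a-dimethyl-3-methylidene-3a,4,6,7,8,8a,9,9a-octahydronaphtho[2,3-b]furan-2(3H)-one | O=C1C(=C)[C@H]2CC3=C(C)[C@@H](O[Si](C)(C)C(C)(C)C)CC[C@]3(C)C[C@H]2O1 | intermediate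
25 | lithium 2-[(2R,3R,4aR,7S)-7-{[tert-butyl(dimethyl)silyl]oxy}-3-hydroxy-4a,8-dimethyl-1,2,3,4,4a,5,6,7-octahydronaphthalen-2-yl]prop-2-enoate | [Li+].[O-]C(=O)C(=C)[C@H]1CC2=C(C)[C@@H](O[Si](C)(C)C(C)(C)C)CC[C@]2(C)C[C@H]1O | intermediate
26 | methyl 2-[(2R,3R,4aR,7S)-7-{[tert-butyl(dimethyl)silyl]oxy}-3-hydroxy-4a,8-dimethyl-1,2,3,4,4a,5,6,7-octahydronaphthalen-2-yl]prop-2-enoate | C=C(C(=O)OC)[C@H]1CC2=C(C)[C@@H](O[Si](C)(C)C(C)(C)C)CC[C@]2(C)C[C@H]1O | intermediate
27 | methyl 2-[(2R,3R,4aR,7S)-3-acetoxy-7-{[tert-butyl(dimethyl)silyl]oxy}-4a,8-dimethyl-1,2,3,4,4a,5,6,7-octahydronaphthalen-2-yl]prop-2-enoate | C=C(C(=O)OC)[C@H]1CC2=C(C)[C@@H](O[Si](C)(C)C(C)(C)C)CC[C@]2(C)C[C@H]1OC(C)=O | intermediate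
28 | methyl 2-[(2R,3R,4aR,7S)-3-acetoxy-7-hydroxy-4a,8-dimethyl-1,2,3,4,4a,5,6,7-octahydronaphthalen-2-yl]prop-2-enoate | C=C(C(=O)OC)[C@H]1CC2=C(C)[C@@H](O)CC[C@]2(C)C[C@H]1OC(C)=O | intermediate
29 | (E)-3-methylpent-2-enoic acid | OC(=O)/C=C(\C)CC | starting material
30 | methyl 2-[(2R,3R,4aR,7S)-3-acetoxy-4a,8-dimethyl-7-{[(2E)-3-methylpent-2-enoyl]oxy}-1,2,3,4,4a,5,6,7-octahydronaphthalen-2-yl]prop-2-enoate | C=C(C(=O)OC)[C@H]1CC2=C(C)[C@@H](OC(=O)/C=C(\C)CC)CC[C@]2(C)C[C@H]1OC(C)=O | target

**Step count and risks**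

Total step count: 19. Longest linear sequence: 19 steps (1/2 → 30).

Steps most likely to fail:

1. Step 8 (proposed method). The alkenyl-palladium may be reduced by formate before it inserts, the enantiofacial discrimination in the insertion may be poor, and the Claisen closure may stall in the Heck medium. Fallback with known chemistry, setting out from 11: a racemic reductive Heck cyclisation with Pd(OAc)2/PPh3/HCO2Na in DMF is run on its own and the racemic Heck ester F1 is isolated. A separate Dieckmann condensation (KOt-Bu, THF) then gives the racemic bicyclic β-keto ester F2. Acid treatment as in step 9 gives the racemic dione F3, which is resolved by preparative chromatography on a chiral stationary phase. The route is rejoined at 14.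

2. Step 10. Enamine formation may be unselective (towards C9, or dienamine formation at the enone), and N-alkylation or double alkylation may compete. Fallback setting out from 13: neutral thermolysis in wet DMSO at 150 °C removes the tert-butyl ester with decarboxylation and keeps the ketal, giving the enone ketal F4. Luche reduction gives the 3β-allylic alcohol F5 and silylation gives the silyl ether F6. PPTS in wet acetone unmasks the C8 ketone F7, now the only carbonyl. LDA and methyl bromoacetate with equilibration at C7 give the keto ester F8. L-Selectride followed by PPTS gives the lactone, and the route is rejoined at 21.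

3. Step 16. The γ-hydroxy ester may re-close to the lactone, and hydroxide may add in conjugate fashion to the methylene lactone. Fallback setting out from 22, with the lactone opened before the alkene is unveiled: LiOH in aqueous THF, adjustment to about pH 6 and TMSCHN2 give the amino hydroxy ester F9. Immediate acetylation (Ac2O, DMAP) gives the amino acetate F10. Methylation with MeI and elimination with aqueous NaHCO3 then form the acrylate, and the route is rejoined at 27.

Further compounds
F1 | step 8 | racemic methyl (2Z)-2-{7-[3-(tert-butoxy)-3-oxopropyl]-7-methyl-1,4-dioxaspiro[4.5]decan-8-ylidene}propanoate | COC(=O)/C(C)=C1/CCC2(OCCO2)CC1(C)CCC(=O)OC(C)(C)C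
F2 | step 8 | racemic tert-butyl 3,3-(ethylenedioxy)-4a,8-dimethyl-7-oxo-1,2,3,4,4a,5,6,7-octahydronaphthalene-6-carboxylate | CC1=C2CCC3(OCCO3)CC2(C)CC(C(=O)OC(C)(C)C)C1=O
F3 | step 8 | racemic 4a,8-dimethyl-1,2,4,4a,5,6-hexahydronaphthalene-3,7-dione | CC1=C2CCC(=O)CC2(C)CCC1=O
F4 | step 10 | (4aR)-3,3-(ethylenedioxy)-4a,8-dimethyl-1,2,3,4,4a,5-hexahydronaphthalen-7(6H)-one | CC1=C2CCC3(OCCO3)C[C@@]2(C)CCC1=O
F5 | step 10 | (4aR,7S)-3,3-(ethylenedioxy)-4a,8-dimethyl-1,2,3,4,4a,5,6,7-octahydronaphthalen-7-ol | CC1=C2CCC3(OCCO3)C[C@@]2(C)CC[C@@H]1O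
F6 | step 10 | tert-butyl{[(4aR,7S)-3,3-(ethylenedioxy)-4a,8-dimethyl-1,2,3,4,4a,5,6,7-octahydronaphthalen-7-yl]oxy}dimethylsilane | CC1=C2CCC3(OCCO3)C[C@@]2(C)CC[C@@H]1O[Si](C)(C)C(C)(C)C
F7 | step 10 | (4aR,7S)-7-{[tert-butyl(dimethyl)silyl]oxy}-4a,8-dimethyl-1,4,4a,5,6,7-hexahydronaphthalen-3(2H)-one | CC1=C2CCC(=O)C[C@@]2(C)CC[C@@H]1O[Si](C)(C)C(C)(C)C
F8 | step 10 | methyl 2-[(2R,4aR,7S)-7-{[tert-butyl(dimethyl)silyl]oxy}-4a,8-dimethyl-3-oxo-1,2,3,4,4a,5,6,7-octahydronaphthalen-2-yl]acetate | COC(=O)C[C@H]1CC2=C(C)[C@@H](O[Si](C)(C)C(C)(C)C)CC[C@]2(C)CC1=O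
F9 | step 16 | methyl 2-[(2R,3R,4aR,7S)-7-{[tert-butyl(dimethyl)silyl]oxy}-3-hydroxy-4a,8-dimethyl-1,2,3,4,4a,5,6,7-octahydronaphthalen-2-yl]-3-(dimethylamino)propanoate | COC(=O)C(CN(C)C)[C@H]1CC2=C(C)[C@@H](O[Si](C)(C)C(C)(C)C)CC[C@]2(C)C[C@H]1O
F10 | step 16 | methyl 2-[(2R,3R,4aR,7S)-3-acetoxy-7-{[tert-butyl(dimethyl)silyl]oxy}-4a,8-dimethyl-1,2,3,4,4a,5,6,7-octahydronaphthalen-2-yl]-3-(dimethylamino)propanoate | COC(=O)C(CN(C)C)[C@H]1CC2=C(C)[C@@H](O[Si](C)(C)C(C)(C)C)CC[C@]2(C)C[C@H]1OC(C)=O
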